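**Plan**
- Retrosynthesis cuts the benzylic CH2–CH= bond and the =C–CH3 bond (alkyne carboalumination, then alkenyl–benzyl coupling), then the CH2–C≡ bond (acetylide alkylation), then, in one operation, the bridgehead CH–CH2 bond and the O–C(CH3) bond of the 7-oxabicyclo[2.2.1]heptane.
- Enabling feature: the oxolane ring of the bicycle (O, bridgehead CH, CH2, CH2, bridgehead C–CH3) is a C=O unit plus a three-carbon unit, and the two-carbon chain on the ring CH next to C–CH3 is exo, on the side of the bridging O. The O can therefore be tied to the chain end as a tetrahydropyran lactol (temporary ring), and the three carbons can be a 1-methylcyclopropane.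
- Forward: the δ-lactone ring comes first (asymmetric isopropenyl addition, gem-dimethylation, cyclopropanation, reductive acetylation). The key step then closes the cyclohexane ring, then the oxygen bridge, and opens the temporary ring to a 2-bromoethyl chain, which is joined to the arene through an alkyne.
- Stereochemistry: the single lactone stereocentre (catalyst control) is relayed to both bridgeheads by the tether; the E alkene comes from syn carbometalation and stereoretentive coupling.

Key step: step 5

Remark: (S)-BINAP in step 1 is taken as the ligand enantiomer that gives the 4S lactone, by analogy with additions to cyclic enones; if the sense were opposite, (R)-BINAP would be used and nothing else changes.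

**Step 1**
Reactants: 1 5,6-dihydro-2H-pyran-2-one; 2 2-(prop-1-en-2-yl)-4,4,5,5-tetramethyl-1,3,2-dioxaborolane
Product: 3 (4S)-4-(prop-1-en-2-yl)oxan-2-one
Conditions: [RhCl(cod)]2 (2.5 mol %), (S)-BINAP (6 mol %), KOH (10 mol %), dioxane/H2O 10:1, 40 °C; 1 M HCl work-up (relactonisation)
Reagents that add atoms: none
Why: Rhodium-catalysed asymmetric 1,4-addition of an alkenylboron reagent to the unsaturated δ-lactone (Hayashi–Miyaura reaction), in which the alkenylrhodium–BINAP complex should insert the C=C bond on one enantioface and so set the 4S centre, the only stereocentre brought in from outside.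

**Step 2**
Reactants: 3 (4S)-4-(prop-1-en-2-yl)oxan-2-one
Product: 5 (4R)-3,3-dimethyl-4-(prop-1-en-2-yl)oxan-2-one, via (4S)-3-methyl-4-(prop-1-en-2-yl)oxan-2-one 4 (not isolated)
Conditions: LiN(i-Pr)2 (1.1 equiv), THF, −78 °C, then MeI (1.05 equiv), −78 → −40 °C; recooled to −78 °C, LiN(i-Pr)2 (1.3 equiv), then MeI (3 equiv), DMPU, −78 → 0 °C
Reagents that add atoms: iodomethane, CI
Why: Two successive lactone enolate C-methylations (enolate alkylation) should build the quaternary α-carbon, which carries no stereocentre, while C4 has no acidic hydrogen and keeps its configuration (the descriptor changes to R only through the priority rules).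

**Step 3**
Reactants: 5 (4R)-3,3-dimethyl-4-(prop-1-en-2-yl)oxan-2-one
Product: 6 (4R)-3,3-dimethyl-4-(1-methylcyclopropyl)oxan-2-one
Conditions: ZnEt2 (3 equiv), CH2I2 (3 equiv), CH2Cl2, 0 °C → rt
Reagents that add atoms: diiodomethane, ICI
Why: Simmons–Smith cyclopropanation (Furukawa variant) of the 1,1-disubstituted alkene, whose exposed CH2 terminus should accept the zinc carbenoid while the lactone is inert; no stereocentre is formed because the new ring carbon carries two CH2 groups.

**Step 4**
Reactants: 6 (4R)-3,3-dimethyl-4-(1-methylcyclopropyl)oxan-2-one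
Product: 8 (4R)-3,3-dimethyl-4-(1-methylcyclopropyl)oxan-2-yl acetate (both anomers), via diisobutylaluminium lactolate 7 (not isolated)
Conditions: i-Bu2AlH (1.2 equiv), CH2Cl2, −78 °C; then pyridine, DMAP, Ac2O, −78 → −20 °C
Reagents that add atoms: acetic anhydride, CC(=O)OC(C)=O
Why: Partial reduction of the lactone to the tetrahedral aluminium lactolate, which the quaternary α-carbon should keep from collapsing, followed by O-acetylation in the same flask (reductive acetylation); the anomeric mixture is of no consequence because both anomers give the same cation in step 5.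

**Step 5**
Reactants: 8 (4R)-3,3-dimethyl-4-(1-methylcyclopropyl)oxan-2-yl acetate
Product: 12 (1R,2S,4S)-2-(2-bromoethyl)-1,3,3-trimethyl-7-oxabicyclo[2.2.1]heptane, via cyclic oxocarbenium ion 9 (not isolated), via 6,9,9-trimethyl-2-oxabicyclo[3.3.1]nonan-6-yl cation 10 (not isolated), via tricyclic trialkyloxonium ion 11 (not isolated)
Conditions: SnBr4 (1.5 equiv), 2,6-di-tert-butyl-4-methylpyridine (0.2 equiv), CH2Cl2, −78 → 0 °C; aq NaHCO3
Reagents that add atoms: tin tetrabromide, Br[Sn](Br)(Br)Br
Why: Proposed new method: SnBr4 should ionise either anomer of 8 to the six-membered oxocarbenium ion 9, which cannot lose a proton to an enol ether because its α-carbon is quaternary; the C(quaternary)–CH2 σ-bond of the pseudoaxial 1-methylcyclopropyl group then attacks the cationic carbon (homo-Prins edge attack, new bond at the CH2 carbon, charge at the tertiary carbon, cation 10), the ring oxygen closes on that cation to the oxonium ion 11, and bromide opens 11 by SN2 at its only primary O–CH2 carbon, which frees the bridging ether and leaves the former tether as the 2-bromoethyl chain. The closest known reaction types are the SnBr4-mediated Prins cyclisation of α-acetoxy ethers with alkenes and the Lewis-acid (3+2) annulation of donor–acceptor cyclopropanes with aldehydes; what is new is a cyclopropane without acceptor groups as the three-carbon partner, argued from the known electrophilic opening of 1,1-dialkylcyclopropanes at the less substituted carbon and from the 1,3-diaxial proximity of the two partners on the ring. The carbocycle closes in a 6-endo mode with respect to the cleaved cyclopropane bond (both of its carbons end in the new cyclohexane), and the oxolane ring closes by transannular five-membered capture of the tertiary cation by oxygen across the boat of that cyclohexane. The CH bridgehead is set by the tether, since the cyclopropyl group can reach the oxocarbenium carbon only on the ring face it occupies; the C(CH3) bridgehead follows because a one-atom oxygen bridge can span the ring only cis; and the side chain is exo because it is the remnant of the temporary ring that held it to the same oxygen. The step needs the σ-bond to compete with bromide for 9 and needs 10 to end as ether and not as tertiary bromide or alkene; bromide capture of 9 and of 10 is reversible under SnBr4 and alkenes from proton loss can re-enter by protonation, whereas dealkylation of 11 at the primary carbon is irreversible, so these species should funnel into 12. The two cyclopropane CH2 groups lead to the same product, so no selection between them is required.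

**Step 6**
Reactants: 12 (1R,2S,4S)-2-(2-bromoethyl)-1,3,3-trimethyl-7-oxabicyclo[2.2.1]heptane
Product: 13 (1R,2S,4S)-2-(but-3-yn-1-yl)-1,3,3-trimethyl-7-oxabicyclo[2.2.1]heptane
Conditions: LiC≡CH·H2NCH2CH2NH2 (3 equiv), DMSO, 15 °C → rt
Reagents that add atoms: lithium acetylide ethylenediamine complex, [Li]C#C.NCCN
Why: SN2 alkylation of lithium acetylide by the primary bromide in a dipolar aprotic solvent, in which the bicyclic ether is inert to base and no stereocentre is touched.

**Step 7**
Reactants: 14 methyl 4-hydroxy-3-methylbenzoate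
Product: 15 methyl 4-acetoxy-3-methylbenzoate
Conditions: Ac2O, pyridine, DMAP (cat.), CH2Cl2, rt
Reagents that add atoms: acetic anhydride, CC(=O)OC(C)=O
Why: O-Acylation of the phenol, which deactivates the ring toward electrophilic bromination in step 8 and masks the acidic OH toward the organoaluminium reagent in step 9.

**Step 8**
Reactants: 15 methyl 4-acetoxy-3-methylbenzoate
Product: 16 methyl 4-acetoxy-3-(bromomethyl)benzoate
Conditions: NBS (1.05 equiv), AIBN (5 mol %), PhCF3, 85 °C
Reagents that add atoms: N-bromosuccinimide, O=C1CCC(=O)N1Br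
Why: Wohl–Ziegler radical bromination at the only benzylic position, favoured over ring bromination because both the ester and the acetoxy group make the arene electron-poor.

**Step 9**
Reactants: 13 (1R,2S,4S)-2-(but-3-yn-1-yl)-1,3,3-trimethyl-7-oxabicyclo[2.2.1]heptane; 16 methyl 4-acetoxy-3-(bromomethyl)benzoate
Product: 18 methyl 4-acetoxy-3-[(2E)-3-methyl-5-[(1R,2S,4S)-1,3,3-trimethyl-7-oxabicyclo[2.2.1]heptan-2-yl]pent-2-en-1-yl]benzoate, via (E)-alkenyldimethylalane 17 (not isolated)
Conditions: AlMe3 (2.2 equiv), Cp2ZrCl2 (0.25 equiv), CH2Cl2, 0 °C → rt; volatiles removed in vacuo; then 16 (1.1 equiv), Pd(PPh3)4 (5 mol %), THF, rt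
Reagents that add atoms: trimethylaluminium, C[Al](C)C
Why: Zirconium-catalysed carboalumination of the terminal alkyne (Negishi carboalumination) should add CH3 and Al syn with Al at the terminus, and palladium-catalysed coupling of the alkenylalane with the benzylic bromide (Negishi coupling) proceeds with retention, so the E trisubstituted alkene follows from the syn addition.

**Step 10**
Reactants: 18 methyl 4-acetoxy-3-[(2E)-3-methyl-5-[(1R,2S,4S)-1,3,3-trimethyl-7-oxabicyclo[2.2.1]heptan-2-yl]pent-2-en-1-yl]benzoate
Product: 19 4-hydroxy-3-[(2E)-3-methyl-5-[(1R,2S,4S)-1,3,3-trimethyl-7-oxabicyclo[2.2.1]heptan-2-yl]pent-2-en-1-yl]benzoic acid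
Conditions: LiOH (6 equiv), THF/MeOH/H2O 3:1:1, rt → 45 °C; then 1 M HCl to pH 4, 0 °C
Reagents that add atoms: lithium hydroxide, [Li+].[OH-]
Why: Saponification of the aryl acetate and the methyl ester by hydroxide in one operation, followed by cold, mild acidification so that neither the strained tertiary ether nor the ortho-allyl phenol is exposed to strong acid; no stereocentre is involved.

**Compound list**
1 | 5,6-dihydro-2H-pyran-2-one | O=C1C=CCCO1 | starting material
2 | 2-(prop-1-en-2-yl)-4,4,5,5-tetramethyl-1,3,2-dioxaborolane (isopropenylboronic acid pinacol ester) | CC(=C)B1OC(C)(C)C(C)(C)O1 | starting material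
3 | (4S)-4-(prop-1-en-2-yl)oxan-2-one | O=C1OCC[C@H](C(C)=C)C1 | intermediate
4 | (4S)-3-methyl-4-(prop-1-en-2-yl)oxan-2-one (C3 epimers, trans expected to predominate; not isolated) | O=C1OCC[C@H](C(C)=C)C1C | intermediate
5 | (4R)-3,3-dimethyl-4-(prop-1-en-2-yl)oxan-2-one | O=C1OCC[C@H](C(C)=C)C1(C)C | intermediate
6 | (4R)-3,3-dimethyl-4-(1-methylcyclopropyl)oxan-2-one | O=C1OCC[C@H](C2(C)CC2)C1(C)C | intermediate
7 | diisobutylaluminium lactolate of 6 (O–Al at C2, 4R; not isolated) | CC(C)C[Al](CC(C)C)OC1OCC[C@H](C2(C)CC2)C1(C)C | intermediate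
8 | (4R)-3,3-dimethyl-4-(1-methylcyclopropyl)oxan-2-yl acetate (both anomers) | CC(=O)OC1OCC[C@H](C2(C)CC2)C1(C)C | intermediate
9 | cyclic oxocarbenium ion from 8 (O1=C2 cation of the oxane ring, 4R, bromostannate ion pair; not isolated) | [CH]1=[O+]CC[C@H](C2(C)CC2)C1(C)C | intermediate
10 | 6,9,9-trimethyl-2-oxabicyclo[3.3.1]nonan-6-yl cation (bridgehead configurations fixed by the 4R centre of 8; not isolated) | C1C[C@H]2C(C)(C)[C@@H](O1)CC[C+]2C | intermediate
11 | tricyclic trialkyloxonium ion (7-oxabicyclo[2.2.1]heptane whose O is also bonded to the end of the exo two-carbon chain on C2; not isolated) | C3C[C@H]1C(C)(C)[C@@H]2CC[C@@]1(C)[O+]23 | intermediate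
12 | (1R,2S,4S)-2-(2-bromoethyl)-1,3,3-trimethyl-7-oxabicyclo[2.2.1]heptane | BrCC[C@H]1C(C)(C)[C@@H]2CC[C@@]1(C)O2 | intermediate
13 | (1R,2S,4S)-2-(but-3-yn-1-yl)-1,3,3-trimethyl-7-oxabicyclo[2.2.1]heptane | C#CCC[C@H]1C(C)(C)[C@@H]2CC[C@@]1(C)O2 | intermediate
14 | methyl 4-hydroxy-3-methylbenzoate | COC(=O)c1ccc(O)c(C)c1 | starting material
15 | methyl 4-acetoxy-3-methylbenzoate | COC(=O)c1ccc(OC(C)=O)c(C)c1 | intermediate
16 | methyl 4-acetoxy-3-(bromomethyl)benzoate | COC(=O)c1ccc(OC(C)=O)c(CBr)c1 | intermediate
17 | dimethyl[(1E)-2-methyl-4-[(1R,2S,4S)-1,3,3-trimethyl-7-oxabicyclo[2.2.1]heptan-2-yl]but-1-en-1-yl]alane (not isolated) | C/C(=C\[Al](C)C)CC[C@H]1C(C)(C)[C@@H]2CC[C@@]1(C)O2 | intermediate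
18 | methyl 4-acetoxy-3-[(2E)-3-methyl-5-[(1R,2S,4S)-1,3,3-trimethyl-7-oxabicyclo[2.2.1]heptan-2-yl]pent-2-en-1-yl]benzoate | C/C(=C\Cc1cc(C(=O)OC)ccc1OC(C)=O)CC[C@H]1C(C)(C)[C@@H]2CC[C@@]1(C)O2 | intermediate
19 | 4-hydroxy-3-[(2E)-3-methyl-5-[(1R,2S,4S)-1,3,3-trimethyl-7-oxabicyclo[2.2.1]heptan-2-yl]pent-2-en-1-yl]benzoic acid | C/C(=C\Cc1cc(C(=O)O)ccc1O)CC[C@H]1C(C)(C)[C@@H]2CC[C@@]1(C)O2 | target

**Totals**
Total step count: 10. Longest linear sequence: 8 steps (1 → 3 → 5 → 6 → 8 → 12 → 13 → 18 → 19); the arene branch (14 → 15 → 16) joins at step 9.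

**Steps most likely to fail**

1. Step 5 (proposed new method). The cyclopropane σ-bond may not be nucleophilic enough toward the oxocarbenium ion, so that 9 is only captured reversibly by bromide and returns as lactol on work-up; traces of HBr may open the cyclopropane; or the cascade may stall at the tertiary bromide derived from 10. The fallback uses known chemistry, sets out from 5 and comes back at 12. Lactone 5 is reduced with i-Bu2AlH (CH2Cl2, −78 °C) to the lactol (4R)-3,3-dimethyl-4-(prop-1-en-2-yl)oxan-2-ol F1. F1 reacts through its open hydroxy-aldehyde form with the enantiomer of B-allyldiisopinocampheylborane prepared from (+)-α-pinene (Brown allylation, Et2O, −78 °C; NaOH/H2O2), expected to add to the Si face under reagent control, to give (3R,5S)-4,4-dimethyl-3-(prop-1-en-2-yl)oct-7-ene-1,5-diol F2. Ring-closing metathesis with the second-generation Grubbs catalyst (CH2Cl2, 40 °C) closes the carbocycle to (1S,5R)-5-(2-hydroxyethyl)-4,6,6-trimethylcyclohex-3-en-1-ol F3. Appel bromination of the primary hydroxyl (CBr4, PPh3, CH2Cl2, 0 °C) gives (1S,5R)-5-(2-bromoethyl)-4,6,6-trimethylcyclohex-3-en-1-ol F4. Camphorsulfonic acid (cat., CH2Cl2, rt) then adds the secondary hydroxyl across the trisubstituted alkene at its methyl-bearing carbon (acid-catalysed hydroalkoxylation of a cyclohex-3-enol) to give 12.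

2. Step 9. The Lewis-acidic AlMe3/zirconocene medium may ionise the tertiary C–O bond of the strained bridging ether, and the alkenylalane may attack the acetate or the ester of 16 before cross-coupling. The fallback sets out from 13 and comes back at 18. Copper-catalysed syn-methylboration of 13 (CuCl, xantphos, NaOt-Bu, B2pin2, MeI, THF, rt) places boron at the terminus and CH3 at the internal carbon to give 4,4,5,5-tetramethyl-2-[(1E)-2-methyl-4-[(1R,2S,4S)-1,3,3-trimethyl-7-oxabicyclo[2.2.1]heptan-2-yl]but-1-en-1-yl]-1,3,2-dioxaborolane F5. Suzuki–Miyaura coupling of F5 with 16 (PdCl2(dppf), K3PO4, toluene/H2O, 50 °C) gives 18 with retention of the alkene geometry and without a strong Lewis acid.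

3. Step 1. Slow transmetalation of the α-branched alkenylboronate with competing protodeboronation, and hydrolytic opening of the lactone in the aqueous base, may give low conversion or eroded enantioselectivity. The fallback sets out from 1 and comes back at 4, then 5. Copper-catalysed enantioselective conjugate addition of isopropenylmagnesium bromide to 1 (CuBr·SMe2, a Josiphos-type ferrocenyl diphosphine, t-BuOMe, −78 °C) gives the bromomagnesium enolate of 3 F6. F6 is C-methylated in the same flask (MeI, DMPU, −78 → 0 °C) to give 4, here isolated; one further enolate methylation (LiN(i-Pr)2, MeI, DMPU, THF) leads to 5. The stereocentre and the first methyl group are thus set in one tandem operation from a hard organometallic reagent.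

**Further compounds**
F1 | step 5 | (4R)-3,3-dimethyl-4-(prop-1-en-2-yl)oxan-2-ol | OC1OCC[C@H](C(C)=C)C1(C)C
F2 | step 5 | (3R,5S)-4,4-dimethyl-3-(prop-1-en-2-yl)oct-7-ene-1,5-diol | OCC[C@H](C(C)=C)C(C)(C)[C@@H](O)CC=C
F3 | step 5 | (1S,5R)-5-(2-hydroxyethyl)-4,6,6-trimethylcyclohex-3-en-1-ol | OCC[C@H]1C(C)(C)[C@@H](O)CC=C1C
F4 | step 5 | (1S,5R)-5-(2-bromoethyl)-4,6,6-trimethylcyclohex-3-en-1-ol | BrCC[C@H]1C(C)(C)[C@@H](O)CC=C1C
F5 | step 9 | 4,4,5,5-tetramethyl-2-[(1E)-2-methyl-4-[(1R,2S,4S)-1,3,3-trimethyl-7-oxabicyclo[2.2.1]heptan-2-yl]but-1-en-1-yl]-1,3,2-dioxaborolane | C/C(=C\B1OC(C)(C)C(C)(C)O1)CC[C@H]1C(C)(C)[C@@H]2CC[C@@]1(C)O2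
F6 | step 1 | bromomagnesium enolate of 3 (4S; O-bound magnesium at C2, C2=C3 double bond) | Br[Mg]OC1=C[C@@H](C(C)=C)CCO1
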